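Start from the charge.

| flask | starting material | second substrate | free enzyme | remark | time |
|---|---|---|---|---|---|
| Friday's | 0.13 M | 0.123 M | 26 µM | run made earlier |  |
| Sunday's | 0.13 M | 0.082 M | 26 µM | run made earlier |  |
| Wednesday's | 0.13 M | 0.18 M | 26 µM | run made earlier |  |
| Tuesday's | 0.13 M | 0.123 M | 39 µM | run made earlier |  |
| midnight | 0.13 M | 0.123 M (fed, over 1.5 min) | 26 µM | all else is in the flask from the start; the feed brings no volume worth counting | 10 min |
| summer | 0.13 M (fed, over 6.0 min) | 0.123 M | 26 µM | all else is in the flask from the start; the feed brings no volume worth counting | 10 min |
| spring | 0.13 M | 0.123 M (fed, over 6.0 min) | 26 µM | all else is in the flask from the start; the feed brings no volume worth counting | 10 min |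
| dawn | 0.13 M | 0.123 M | 26 µM | everything together at the start | 10 min |

- Friday's (time / min: target / %): 2.00: 21.4; 4.00: 39.5; 6.00: 57.4; 8.00: 71.6; 10.0: 84.2
- Sunday's (time / min: target / %): 2.00: 19.4; 4.00: 35.7; 6.00: 50.4; 8.00: 56.4; 10.0: 58.4
- Wednesday's (time / min: target / %): 0.833: 7.8; 2.50: 28.2; 5.00: 52.8; 8.00: 79.3; 10.0: 92.5
- Tuesday's (time / min: target / %): 0.833: 13.3; 1.50: 25.7; 3.00: 45.2; 5.00: 69.2; 10.0: 93.9

(each reading ± 1 percentage point)



- which flask leads in amount of target, in percent of the starting material charged ("all alike" within 1.5 percentage points) (midnight / summer / spring / dawn / all alike)
- how much target is there at the end, in percent of the starting material charged: midnight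
- how much target is there at the end, in percent of the starting material charged: summer
- how much target is there at the end, in percent of the starting material charged: spring
- how much target is there at the end, in percent of the starting material charged: dawn

1. There is less second substrate than starting material, and Sunday's run flattens at 58.4%, just under the 63.1% that its own charges allow, so I read the reaction as one for one. For midnight, summer, spring and dawn, second substrate charged over starting material charged gives 94.6%, and that ratio is my ceiling: the target that the limiting reagent can pay for.

2. The bench rule I try on dawn is that it keeps its opening pace. Dawn has Friday's recipe, and Friday makes 21.4% in 2.00 min, so at that pace the ceiling comes after 8.84 min, sooner than 10 min. But Friday ends at 84.2%, below the ceiling, so on Friday's recipe the rule stops holding before the end, and I go round again with Friday's late pace, 13 percentage points in the last 2.00 min.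

3. I put dawn near Friday's 84.2%. In midnight the second substrate arrives 0.750 min late on average, and at the late pace that gives 79.5%.

4. In summer and spring the feed takes 6.0 min, which is 0.679 of my ceiling time, so I expect the feed to run ahead of the flask and the average lag of 3.00 min not to be paid in full. Friday's level at 7.00 min, about 64.5%, is therefore my low mark for both, and I put dawn first.

5. The forecast also puts dawn first: dawn 84.3%, midnight 82.7%, which stands above mine, summer 79.5% and spring 77%. Its ground is “With no inhibition, feeding only starves the reaction and costs time.”

6. The flasks give dawn the lead: dawn 82.0%, midnight 80.3%, summer 74.1%, spring 73.1%.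

    starting material + free enzyme ⇌ first complex (K = 11.0 M⁻¹, k = 9630 M⁻¹ s⁻¹)
    first complex → loaded enzyme + first product (k = 77.7 s⁻¹)
    second substrate + loaded enzyme ⇌ second complex (K = 32.0 M⁻¹, k = 4010 M⁻¹ s⁻¹)
    second complex → free enzyme + target (k = 15.2 s⁻¹)
    free enzyme ⇌ dormant form (K = 0.358, k = 0.00115 s⁻¹)

7. The gap of 8.9 points between dawn and spring shrinks to 1.5 points when the same flasks run without the falling back of second complex to second substrate + loaded enzyme. After 100 min, dawn stands at 94.6% and spring at 94.6%, both at the ceiling, so the feed in spring has cost time. For dawn with 0.074 M of second substrate, the ceiling falls to 56.9%, and Friday's opening pace reaches it after 5.32 min, so I expect that flask close under it. It gives 55.6%.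

All runs stem from a simulated flask for substances that don't exist; the scatter is artificial.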